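Slowness is what you see first: after 10.0 min, target stands at 2.24 mM in maple and 2.30 mM in elm, although they were charged 5 mM and 20 mM. So reckon in mM, not percent.

| flask | substrate | gas phase | remark | time |
|---|---|---|---|---|
| maple | 5 mM | 0.84 mM (held) | run made earlier |  |
| elm | 20 mM | 0.84 mM (held) | run made earlier |  |
| flask | 10 mM | 0.84 mM (held) |  | 12 min |

| run | time / min | target / % |
|---|---|---|
| maple | 0.833 | 5.9 |
| maple | 1.33 | 10.3 |
| maple | 2.50 | 18.0 |
| maple | 5.00 | 30.2 |
| maple | 10.0 | 44.8 |
| elm | 2.00 | 5.1 |
| elm | 4.00 | 7.6 |
| elm | 6.00 | 7.6 |
| elm | 8.00 | 8.6 |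
| elm | 10.0 | 11.5 |

(each reading ± 0.5 percentage points)

* the target standing at 12 min, as a percentage of the substrate charged
* the change that raises the amount of target at 12 min, in percent of the substrate charged most ("none" if none brings more than 2 percentage points) (midnight / summer / none)
* amount of target at 12 min, in percent of the substrate charged, after midnight

- midnight: doubling the saturation concentration of gas phase, all else as stated
- summer: doubling the transfer coefficient of the gas phase, all else as stated

Maple gained 0.146 mM min⁻¹ between 5.00 min and 10.0 min: this net rate of formation of target over a late stretch is the late ration. Over its first 2.00 min elm gained faster than that, at 0.510 mM min⁻¹.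

From above, hold that fast ration for the whole time:

0.510 mM min⁻¹ × 12 min = 6.12 mM, or 61.2 % of the flask's charge.

That is loose, since the fast ration is higher than maple's late ration. So tighten it, fast ration to 5.00 min and late ration afterwards:

(0.510 mM min⁻¹ × 5.00 min + 0.146 mM min⁻¹ × 7.00 min) / 10 mM = 35.7 %.

From below: target was still rising at the last reading of both runs, and I expect a charge between theirs to stand no lower than the lower of them:

2.24 mM / 10 mM = 22.4 %.

The forecast gives 28 %, inside my bracket, with a range of 22 % to 34 %. It picks midnight at 45 %, and says: "Something tied to substrate therefore seems to throttle the rate".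

The flask gives 28.5 %. Midnight gives 44.5 %, adding 16 percentage points against 6.9 points for summer.

    gas phase ⇌ dissolved gas, rate k1*(csat - [dissolved gas]) (kL = 1.30 min⁻¹)
    substrate + dissolved gas → target (k = 310 M⁻¹ min⁻¹)
    substrate + target → side product (k = 34.0 M⁻¹ min⁻¹)
    target ⇌ isomer of the product (K = 0.120, k = 0.0640 min⁻¹)
    dissolved gas ⇌ dormant form (K = 11.0, k = 0.0930 min⁻¹)

At 4.74 min, this flask makes target 1.60 times as fast as it uses it, and the step to target takes substrate 1.8 times as fast as the step to side product. From its reading at 5.0 min to 12 min, the flask's own late ration is 0.150 mM min⁻¹, beside maple's 0.146 mM min⁻¹. Carrying maple's ration from 18.0 % at 5.0 min to the neighbouring reading at 8.0 min gives 22.4 %, and that reading stands at 23.5 %.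

The runs come from a simulation on assumed constants, and the scatter is random.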